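**Strategy.** Ring B of the bicyclo[3.3.1]nonane is opened at C5–C6 and C1–C8. This exposes a flat, mirror-symmetric 3,5-diprenylated acylphloroglucinol (ring A, whose two prenyl-bearing carbons are homotopic nucleophiles) and a C6–C7–C8 bis-electrophile. The key step is an enantioselective alkylative dearomatization–annulation: a double Michael addition to an α-(1-acetoxy-1-methylethyl)acrolein under chiral phase-transfer catalysis. In one operation it should form both bonds, ring B, the two quaternary bridgeheads C1 and C5 and, through an epimerizable formyl group, the exo centre C7. The formyl group is then converted into the third prenyl group, and the enol and catechol are unmasked together.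

Key step: step 6

**Remarks.**
- Numbering: C1 is the bridgehead next to C8 (CMe2); C2–C3–C4 is the enolized β-diketone with the aroyl group on C3; C5 is the second bridgehead; C6 is CH2; C7 is CH; C9 is the bridging ketone. Ring A is C1–C2–C3–C4–C5–C9 and ring B is C1–C8–C7–C6–C5–C9.
- Assumption: the enol O-methylation in step 7 is drawn at O4, the less hindered oxygen; the O2 regioisomer, if formed, would behave identically and converge in step 11.
- Assumption: the cinchoninium catalyst is written for step 6; if it induces the opposite sense, the pseudoenantiomeric cinchonidinium salt is used instead.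

**Step 1**
Reactants: 1 3,4-dihydroxybenzoic acid
Product: 2 3,4-bis(p-tolylsulfonyloxy)benzoic acid
Conditions: TsCl (2.4 equiv), NaOH, H2O/THF, 0 °C to rt; then aq. HCl
Reagents that add atoms: p-toluenesulfonyl chloride, Cc1ccc(cc1)S(Cl)(=O)=O
Why: Schotten–Baumann O-sulfonylation of both phenoxides, with any mixed carboxylic–sulfonic anhydride hydrolysed back to the carboxylate before acidification.

**Step 2**
Reactants: 2 3,4-bis(p-tolylsulfonyloxy)benzoic acid; 3 phloroglucinol
Product: 5 [3,4-bis(p-tolylsulfonyloxy)phenyl](2,4,6-trihydroxyphenyl)methanone, via acid chloride 4 (not isolated)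
Conditions: (COCl)2, DMF (cat.), CH2Cl2, rt; evaporate; then 3, AlCl3, PhNO2, 0 to 50 °C; aq. HCl
Reagents that add atoms: none
Why: Friedel–Crafts C-acylation of phloroglucinol should stop after one acylation because the aryl ketone deactivates the ring, and aryl sulfonates are inert to AlCl3.

**Step 3**
Reactants: 5 [3,4-bis(p-tolylsulfonyloxy)phenyl](2,4,6-trihydroxyphenyl)methanone
Product: 6 [3,4-bis(p-tolylsulfonyloxy)phenyl][2,4,6-trihydroxy-3,5-bis(3-methylbut-2-en-1-yl)phenyl]methanone
Conditions: prenyl bromide (2.1 equiv), 5% aq. KOH, 0 °C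
Reagents that add atoms: 1-bromo-3-methylbut-2-ene, CC(C)=CCBr
Why: aqueous C-alkylation of the phloroglucinolate (solvated oxygens favour attack through carbon) at the two free ring positions, while the aryl sulfonates should survive cold dilute alkali.

**Step 4**
Reactants: 7 acetone; 8 isopropenylmagnesium bromide
Product: 10 2,3-dimethylbut-3-en-2-yl acetate, via bromomagnesium alkoxide 9 (not isolated)
Conditions: CH2=C(CH3)MgBr, THF, 0 °C; then Ac2O, 0 °C to rt
Reagents that add atoms: acetic anhydride, CC(=O)OC(C)=O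
Why: Grignard 1,2-addition to the ketone followed by O-acylation of the tertiary magnesium alkoxide in the same flask.

**Step 5**
Reactants: 10 2,3-dimethylbut-3-en-2-yl acetate
Product: 11 3-acetoxy-3-methyl-2-methylidenebutanal
Conditions: SeO2 (1.1 equiv), 1,4-dioxane, 80 °C
Reagents that add atoms: selenium dioxide, O=[Se]=O
Why: Riley allylic oxidation (ene reaction, then [2,3]-sigmatropic shift) at the only allylic C–H position, the vinylic methyl group, should give the α-methylene aldehyde.

**Step 6**
Reactants: 6 [3,4-bis(p-tolylsulfonyloxy)phenyl][2,4,6-trihydroxy-3,5-bis(3-methylbut-2-en-1-yl)phenyl]methanone; 11 3-acetoxy-3-methyl-2-methylidenebutanal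
Product: 14 (1S,5S,7R)-3-[3,4-bis(p-tolylsulfonyloxy)benzoyl]-4-hydroxy-8,8-dimethyl-1,5-bis(3-methylbut-2-en-1-yl)-2,9-dioxobicyclo[3.3.1]non-3-ene-7-carbaldehyde (formyl group exo), via dearomatized enal 12 (not isolated), via adamantane aldol 13 (not isolated)
Conditions: CsOH·H2O (5 equiv), O(9)-allyl-N-(9-anthracenylmethyl)cinchoninium bromide (25 mol %), 4 Å MS, CH2Cl2, −50 °C; filter, exchange solvent; KN(SiMe3)2 (2.5 equiv), THF, 65 °C; aq. NH4Cl
Reagents that add atoms: none
Why: The caesium phenolate of 6, ion-paired with the chiral ammonium cation, adds through one prenyl-bearing ring carbon to the CH2 terminus of 11 and the enolate expels acetate (Michael addition/E1cB, a net SN2′ alkylative dearomatization) to give enal 12, whose remaining enolate adds through the second prenyl-bearing carbon to the β,β-dimethyl terminus and forms the C1–C8 bond between two quaternary carbons. The closest known reaction type is the alkylative dearomatization–annulation of acylphloroglucinols with α-(1-acyloxyalkyl) enals under chiral phase-transfer catalysis, a double-Michael α,α′-annulation. Ring B (C1–C8–C7–C6–C5–C9) is closed by a 6-endo-trig intramolecular Michael addition with the ring A enolate as nucleophile. C5 is set in the first, intermolecular C–C bond formation by the chiral ion pair, which distinguishes the two mirror-related faces of each prenylated carbon; C1 follows from C5 because the three-carbon tether can only reach the second carbon on the same face; C7 is set under thermodynamic control, since its enolizable formyl group should settle equatorial (exo) on chair ring B. Any C7-endo aldehyde parked at low temperature as the C3 aldol (adamantane carbinol 13) should be returned by retro-aldol on heating with KN(SiMe3)2, so all C7 isomers converge on 14. The step needs C- rather than O-alkylation and reaction at the two prenylated carbons rather than at the acyl-bearing carbon, which the soft, reversible Michael manifold and the deactivating, blocking aroyl group on C3 should secure.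

**Step 7**
Reactants: 14 bicyclic aldehyde
Product: 15 (1S,5S,7R)-3-[3,4-bis(p-tolylsulfonyloxy)benzoyl]-4-methoxy-8,8-dimethyl-1,5-bis(3-methylbut-2-en-1-yl)-2,9-dioxobicyclo[3.3.1]non-3-ene-7-carbaldehyde
Conditions: Me3SiCHN2, i-Pr2NEt, MeCN/MeOH, 0 °C to rt
Reagents that add atoms: (trimethylsilyl)diazomethane, C[Si](C)(C)C=[N+]=[N-]
Why: diazomethane-type O-methylation of the acidic vinylogous acid (β-triketone enol), expected at the oxygen remote from the C8 gem-dimethyl group, masks the enol and the C3 nucleophile without touching the aldehyde.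

**Step 8**
Reactants: 15 methyl enol ether aldehyde
Product: 17 1-[(1S,5S,7R)-3-[3,4-bis(p-tolylsulfonyloxy)benzoyl]-4-methoxy-8,8-dimethyl-1,5-bis(3-methylbut-2-en-1-yl)-2,9-dioxobicyclo[3.3.1]non-3-en-7-yl]prop-2-en-1-yl acetate (both carbinol epimers), via bromomagnesium alkoxide 16 (not isolated)
Conditions: CH2=CHMgBr, THF, −78 °C; then Ac2O, DMAP, −78 °C to rt
Reagents that add atoms: vinylmagnesium bromide, C=C[Mg]Br; acetic anhydride, CC(=O)OC(C)=O
Why: Grignard 1,2-addition should be chemoselective for the aldehyde over the C9 ketone (flanked by two quaternary carbons), the vinylogous ester and the aryl sulfonates; the new carbinol centre is uncontrolled and is erased in step 9.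

**Step 9**
Reactants: 17 allylic acetate
Product: 18 (1S,5S,7R)-3-[3,4-bis(p-tolylsulfonyloxy)benzoyl]-4-methoxy-8,8-dimethyl-1,5-bis(3-methylbut-2-en-1-yl)-7-(prop-2-en-1-yl)bicyclo[3.3.1]non-3-ene-2,9-dione
Conditions: Pd2(dba)3 (5 mol %, zerovalent palladium), PBu3, HCO2NH4, THF, 50 °C
Reagents that add atoms: none
Why: Tsuji formate hydrogenolysis (ionization to the π-allylpalladium formate, decarboxylation, hydride delivery to the more substituted allyl terminus) should give the terminal alkene and remove the carbinol centre, leaving C7 untouched.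

**Step 10**
Reactants: 18 7-allyl compound
Product: 19 (1S,5S,7R)-3-[3,4-bis(p-tolylsulfonyloxy)benzoyl]-4-methoxy-8,8-dimethyl-1,5,7-tris(3-methylbut-2-en-1-yl)bicyclo[3.3.1]non-3-ene-2,9-dione
Conditions: second-generation Grubbs catalyst (H2IMes)(PCy3)Cl2Ru=CHPh (10 mol %), 2-methyl-2-butene (excess), CH2Cl2, 40 °C
Reagents that add atoms: 2-methylbut-2-ene, CC=C(C)C
Why: olefin cross-metathesis of the monosubstituted allyl group with 2-methyl-2-butene should install the isopropylidene terminus, while the two trisubstituted prenyl groups can only exchange degenerately.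

**Step 11**
Reactants: 19 protected aristophenone A
Product: 20 aristophenone A, (1S,5S,7R)-3-(3,4-dihydroxybenzoyl)-4-hydroxy-8,8-dimethyl-1,5,7-tris(3-methylbut-2-en-1-yl)bicyclo[3.3.1]non-3-ene-2,9-dione
Conditions: LiOH·H2O (20 equiv), 1,4-dioxane/H2O (degassed), 90 °C, Ar; then aq. HCl to pH 3
Reagents that add atoms: lithium hydroxide, [Li+].[OH-]
Why: hydroxide should cleave the vinylogous methyl ester by addition–elimination and both aryl sulfonates by attack at sulfur, releasing enol and catechol together; no stereocentre is enolizable (C1 and C5 are quaternary, C7 carries no carbonyl).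

**Compound list**
1 | 3,4-dihydroxybenzoic acid | OC(=O)c1ccc(O)c(O)c1 | starting material
2 | 3,4-bis(p-tolylsulfonyloxy)benzoic acid | OC(=O)c1ccc(OS(=O)(=O)c2ccc(C)cc2)c(OS(=O)(=O)c2ccc(C)cc2)c1 | intermediate
3 | phloroglucinol | Oc1cc(O)cc(O)c1 | starting material
4 | 3,4-bis(p-tolylsulfonyloxy)benzoyl chloride | ClC(=O)c1ccc(OS(=O)(=O)c2ccc(C)cc2)c(OS(=O)(=O)c2ccc(C)cc2)c1 | intermediate
5 | [3,4-bis(p-tolylsulfonyloxy)phenyl](2,4,6-trihydroxyphenyl)methanone | O=C(c1ccc(OS(=O)(=O)c2ccc(C)cc2)c(OS(=O)(=O)c2ccc(C)cc2)c1)c1c(O)cc(O)cc1O | intermediate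
6 | [3,4-bis(p-tolylsulfonyloxy)phenyl][2,4,6-trihydroxy-3,5-bis(3-methylbut-2-en-1-yl)phenyl]methanone | CC(C)=CCc1c(O)c(CC=C(C)C)c(O)c(C(=O)c2ccc(OS(=O)(=O)c3ccc(C)cc3)c(OS(=O)(=O)c3ccc(C)cc3)c2)c1O | intermediate
7 | acetone | CC(C)=O | starting material
8 | isopropenylmagnesium bromide | CC(=C)[Mg]Br | starting material
9 | bromomagnesium 2,3-dimethylbut-3-en-2-olate | CC(=C)C(C)(C)O[Mg]Br | intermediate
10 | 2,3-dimethylbut-3-en-2-yl acetate | CC(=C)C(C)(C)OC(C)=O | intermediate
11 | 3-acetoxy-3-methyl-2-methylidenebutanal | CC(=O)OC(C)(C)C(=C)C=O | intermediate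
12 | (6S)-4-[3,4-bis(p-tolylsulfonyloxy)benzoyl]-6-(2-formyl-3-methylbut-2-en-1-yl)-3,5-dihydroxy-2,6-bis(3-methylbut-2-en-1-yl)cyclohexa-2,4-dien-1-one | CC(C)=C(C=O)C[C@]1(CC=C(C)C)C(=O)C(CC=C(C)C)=C(O)C(C(=O)c2ccc(OS(=O)(=O)c3ccc(C)cc3)c(OS(=O)(=O)c3ccc(C)cc3)c2)=C1O | intermediate
13 | adamantane aldol: the C7 formyl carbon of the endo aldehyde bonded to C3 as a secondary carbinol, with C2, C4 and C9 as ketones (carbinol configuration not assigned) | OC1[C@H]2C[C@]3(CC=C(C)C)C(=O)[C@@](CC=C(C)C)(C(=O)[C@@]1(C(=O)c4ccc(OS(=O)(=O)c5ccc(C)cc5)c(OS(=O)(=O)c5ccc(C)cc5)c4)C3=O)C2(C)C | intermediate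
14 | (1S,5S,7R)-3-[3,4-bis(p-tolylsulfonyloxy)benzoyl]-4-hydroxy-8,8-dimethyl-1,5-bis(3-methylbut-2-en-1-yl)-2,9-dioxobicyclo[3.3.1]non-3-ene-7-carbaldehyde | O=C[C@@H]1C[C@]2(CC=C(C)C)C(=O)[C@@](CC=C(C)C)(C(=O)C(C(=O)c3ccc(OS(=O)(=O)c4ccc(C)cc4)c(OS(=O)(=O)c4ccc(C)cc4)c3)=C2O)C1(C)C | intermediate
15 | (1S,5S,7R)-3-[3,4-bis(p-tolylsulfonyloxy)benzoyl]-4-methoxy-8,8-dimethyl-1,5-bis(3-methylbut-2-en-1-yl)-2,9-dioxobicyclo[3.3.1]non-3-ene-7-carbaldehyde | O=C[C@@H]1C[C@]2(CC=C(C)C)C(=O)[C@@](CC=C(C)C)(C(=O)C(C(=O)c3ccc(OS(=O)(=O)c4ccc(C)cc4)c(OS(=O)(=O)c4ccc(C)cc4)c3)=C2OC)C1(C)C | intermediate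
16 | bromomagnesium alkoxide of the vinyl adduct of 15 (both carbinol epimers) | C=CC(O[Mg]Br)[C@@H]1C[C@]2(CC=C(C)C)C(=O)[C@@](CC=C(C)C)(C(=O)C(C(=O)c3ccc(OS(=O)(=O)c4ccc(C)cc4)c(OS(=O)(=O)c4ccc(C)cc4)c3)=C2OC)C1(C)C | intermediate
17 | 1-[(1S,5S,7R)-3-[3,4-bis(p-tolylsulfonyloxy)benzoyl]-4-methoxy-8,8-dimethyl-1,5-bis(3-methylbut-2-en-1-yl)-2,9-dioxobicyclo[3.3.1]non-3-en-7-yl]prop-2-en-1-yl acetate (both carbinol epimers) | C=CC(OC(C)=O)[C@@H]1C[C@]2(CC=C(C)C)C(=O)[C@@](CC=C(C)C)(C(=O)C(C(=O)c3ccc(OS(=O)(=O)c4ccc(C)cc4)c(OS(=O)(=O)c4ccc(C)cc4)c3)=C2OC)C1(C)C | intermediate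
18 | (1S,5S,7R)-3-[3,4-bis(p-tolylsulfonyloxy)benzoyl]-4-methoxy-8,8-dimethyl-1,5-bis(3-methylbut-2-en-1-yl)-7-(prop-2-en-1-yl)bicyclo[3.3.1]non-3-ene-2,9-dione | C=CC[C@@H]1C[C@]2(CC=C(C)C)C(=O)[C@@](CC=C(C)C)(C(=O)C(C(=O)c3ccc(OS(=O)(=O)c4ccc(C)cc4)c(OS(=O)(=O)c4ccc(C)cc4)c3)=C2OC)C1(C)C | intermediate
19 | (1S,5S,7R)-3-[3,4-bis(p-tolylsulfonyloxy)benzoyl]-4-methoxy-8,8-dimethyl-1,5,7-tris(3-methylbut-2-en-1-yl)bicyclo[3.3.1]non-3-ene-2,9-dione | CC(C)=CC[C@@H]1C[C@]2(CC=C(C)C)C(=O)[C@@](CC=C(C)C)(C(=O)C(C(=O)c3ccc(OS(=O)(=O)c4ccc(C)cc4)c(OS(=O)(=O)c4ccc(C)cc4)c3)=C2OC)C1(C)C | intermediate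
20 | aristophenone A | CC(C)=CC[C@@H]1C[C@]2(CC=C(C)C)C(=O)[C@@](CC=C(C)C)(C(=O)C(C(=O)c3ccc(O)c(O)c3)=C2O)C1(C)C | target

**Step count.** Total: 11 steps. Longest linear sequence: 9 steps (1, 2, 3, 6, 7, 8, 9, 10, 11); steps 4 and 5 form the short branch to enal 11.

**Steps most likely to fail, with fallbacks**

1. Step 6. The chiral ion pair may discriminate the two faces poorly in the first C–C bond formation, and material may be lost to O-alkylation or fail to return from the aldol reservoir. Fallback: starting from 6 and 11, the cascade is run without asymmetric induction (KN(SiMe3)2, THF, 65 °C, conditions that favour the open aldehyde). This should give 14 together with its mirror image, ent-aldehyde F1. The mixture is O-methylated as in step 7 to 15 and its mirror image, ent-methyl ether F2. The enantiomers are separated by preparative chromatography on a chiral stationary phase (amylose tris(3,5-dimethylphenylcarbamate)), and the route is rejoined at 15.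

2. Step 3. Over-alkylation (geminal C-prenylation with dearomatization), O-alkylation and slow sulfonate hydrolysis in the alkaline medium may erode the yield. Fallback: starting from 5, the phenoxide alkylation is replaced by an acid-mediated Friedel–Crafts prenylation with 2-methylbut-3-en-2-ol and BF3·OEt2 in 1,4-dioxane at rt (allyl cation attack on the free ring carbons, no base present). The route is rejoined at 6; this fallback makes no new compound (F0).

3. Step 11. The reaction may stall after loss of the first sulfonate, because the second leaving group is a catecholate dianion, and the catecholate may be oxidized in hot alkali. Fallback: starting from 19, the enol ether is cleaved first by SN2 demethylation with LiCl in DMSO at 120 °C to give aristophenone A 3′,4′-di-O-tosylate F3. Both sulfonates are then removed by single-electron reductive S–O cleavage with Mg in MeOH at rt, which does not depend on the leaving-group ability of the phenoxide. The route is rejoined at 20.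

**Further compounds**
F1 | step 6 | ent-aldehyde (mirror image of 14) | O=C[C@H]1C[C@@]2(CC=C(C)C)C(=O)[C@](CC=C(C)C)(C(=O)C(C(=O)c3ccc(OS(=O)(=O)c4ccc(C)cc4)c(OS(=O)(=O)c4ccc(C)cc4)c3)=C2O)C1(C)C
F2 | step 6 | ent-methyl ether (mirror image of 15) | O=C[C@H]1C[C@@]2(CC=C(C)C)C(=O)[C@](CC=C(C)C)(C(=O)C(C(=O)c3ccc(OS(=O)(=O)c4ccc(C)cc4)c(OS(=O)(=O)c4ccc(C)cc4)c3)=C2OC)C1(C)C
F0 | step 3 | none | none
F3 | step 11 | aristophenone A 3′,4′-di-O-tosylate | CC(C)=CC[C@@H]1C[C@]2(CC=C(C)C)C(=O)[C@@](CC=C(C)C)(C(=O)C(C(=O)c3ccc(OS(=O)(=O)c4ccc(C)cc4)c(OS(=O)(=O)c4ccc(C)cc4)c3)=C2O)C1(C)C
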